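Watch one number: the uptake u, the D taken up per Z charged, held against a line.

all flasks: Z 0.050 M
- beta: D 0.46 equiv; run made earlier
- alpha: D 0.89 equiv; run made earlier
- Saturday's: D 0.800 equiv; time 25 h
- Tuesday's: D 1.20 equiv; time 25 h

| run | time / h | E / % | Q / % |
|---|---|---|---|
| beta | 2.50 | 5.1 | 0 |
| beta | 5.00 | 9.4 | 0.9 |
| beta | 8.00 | 12.3 | 2.0 |
| beta | 10.0 | 15.7 | 1.7 |
| beta | 12.0 | 16.6 | 1.9 |
| beta | 15.0 | 19.2 | 2.0 |
| beta | 20.0 | 22.4 | 2.6 |
| alpha | 1.00 | 4.4 | 0 |
| alpha | 2.50 | 8.8 | 0.5 |
| alpha | 5.00 | 15.7 | 1.5 |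
| alpha | 8.00 | 22.3 | 3.0 |
| alpha | 10.0 | 24.7 | 4.2 |
| alpha | 15.0 | 30.9 | 6.1 |
| alpha | 20.0 | 35.5 | 8.1 |

(standard deviation of a reading: 0.5 percentage points)

- which of these holds the largest part of the Z at the end of Saturday's (Z / Q / E)
- which of these holds the largest part of the Z at the end of Tuesday's (Z / Q / E)
- amount of E at the end of Saturday's, in percent of the Z charged

Count D spent: once in E, twice in Q. So at 20.0 h the alpha run keeps 41.9% of its D and the beta run 40.0%, nearly the same share from charges of 0.89 equiv and 0.46 equiv. Treat D as pseudo-first-order, then, and let the alpha share f scale with time as a power. Fold the givens into u, the equivalents of D times (1 minus f to the power t over 20.0 h). Saturday's gets u = 53.0%, Tuesday's 79.5%.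

Spread the uptake by chance over two like sites, with s = u/2 the share taken. Z then holds (1 − s) squared and E holds 2s(1 − s). They are equal at u = 66.7%. Saturday's lies below that line, so Z leads; Tuesday's lies above it, so E leads.

Test it on alpha's last reading. Its uptake 51.7% gives E 38.3% by chance, but the reading is 35.5%. At this reading of the alpha run, the chance value overshoots E by 2.8 percentage points. Saturday's chance value 39.0%, lowered by that gap, gives my 36.1%.

The forecast says Z for Saturday's, E for Tuesday's, and 36% of E. Of Tuesday's it says “This is a close call”.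

    Z + D → L + E (k = 2.70 × 10⁻⁴ M⁻¹ s⁻¹)
    E + D ⇌ L + Q (K = 0.360, k = 2.80 × 10⁻⁴ M⁻¹ s⁻¹)
    G ⇌ Q, rate k3*(cs3 - [Q]) while solid is left; crystals form when [Q] > cs3 (solubility = 16.0 mM, k = 6.20 × 10⁻⁴ s⁻¹)

Saturday's gives E 37.3% beside Z 55.8%; Tuesday's gives E 47.8% over Z 40.6%. In Saturday's, Q stands at 3.47 mM, below saturation at 16 mM, G stays 0%, and crystallising moves E by nothing. Saturday's actual uptake is 51.1% against the reckoned 53.0%. For Saturday's flask left until 4.0 d, reckon u = 78.8%, above the line: there E holds 64.2% and Z 32.4%.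

All runs stem from a simulated flask from invented constants, and the scatter is random.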